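**Assumption:** the SMILES is read literally (both oxiranes are cis, so each derives from a (Z)-olefin); atom labels C1–C15 and the names of ring compounds use germacrane numbering (ring C1–C10, branch C11–C13 on C7, 12,8-olide = lactone from C12 to the oxygen on C8).

## Retrosynthetic overview

1. Target ⇐ bis-epoxy diol 22 by late bis-angeloylation; the oxiranes come from a (1(10)Z,4Z)-diene, C4–C5 by hydroxyl-directed epoxidation from 6-OH, C1–C10 by dioxirane.
2. 6-OH ⇐ 6-ketone by a 1,3-syn reduction steered by 11-OH; the ten-membered ring and the γ-lactone ⇐ one samarium Reformatsky closure of C7–C8 followed by lactonisation (ring order: carbocycle, lactone, oxiranes).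
3. Open chain ⇐ sp3–sp2 Negishi union at C3–C4 of fragment A (C8–C3) and fragment B (C4–C7 with C11–C13).
4. Fragment A ⇐ 4-methylanisole: Birch reduction, then ozonolysis of the enol ether, cuts the ring open and hands its enforced cis geometry to the (Z)-C1(10) olefin (key step).
5. Fragment B ⇐ pent-3-yn-2-one (anti-hydroiodination fixes the (Z)-C4 olefin) and methyl pyruvate (catalytic enantioselective aldol sets C11, from which every other stereocenter is relayed).

## Route

Step 1
Reactants: 1 4-methylanisole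
Product: 2 1-methoxy-4-methylcyclohexa-1,4-diene
Conditions: Li, NH3(l), THF, t-BuOH, −78 to −33 °C; then NH4Cl
Reagents that add atoms: none
Why: Birch reduction protonates the two unsubstituted para-related carbons so that the methoxy- and methyl-bearing carbons stay sp2, giving the skipped diene in which the future C1(10) olefin is held cis by the ring.

Step 2
Reactants: 2 1-methoxy-4-methylcyclohexa-1,4-diene
Product: 4 methyl (3Z)-6,6-dimethoxy-4-methylhex-3-enoate, via aldehyde ester 3 (not isolated)
Conditions: O3 (1.0 equiv), CH2Cl2, −78 °C; Me2S; then HC(OMe)3, TsOH (2 mol %), 0 °C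
Reagents that add atoms: ozone O=[O+][O-]; trimethyl orthoformate COC(OC)OC
Why: Chemoselective ozonolysis of the much more electron-rich enol ether double bond (methoxy carbon becomes the methyl ester, its neighbour the aldehyde, trapped at once as the dimethyl acetal) opens the ring and leaves the trisubstituted olefin untouched with the ring-imposed (Z) geometry of C1(10).

Step 3
Reactants: 4 methyl (3Z)-6,6-dimethoxy-4-methylhex-3-enoate
Product: 5 (3Z)-6,6-dimethoxy-4-methylhex-3-en-1-ol
Conditions: LiAlH4, Et2O, 0 °C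
Reagents that add atoms: none
Why: Hydride reduction of the ester to the primary alcohol, the acetal and the isolated olefin being inert to LiAlH4.

Step 4
Reactants: 5 (3Z)-6,6-dimethoxy-4-methylhex-3-en-1-ol
Product: 6 (3Z)-6-iodo-1,1-dimethoxy-3-methylhex-3-ene
Conditions: I2, PPh3, imidazole, CH2Cl2, 0 °C
Reagents that add atoms: iodine II
Why: Appel-type iodination (SN2 displacement of the alkoxyphosphonium by iodide), buffered by imidazole so that the acetal survives.

Step 5
Reactants: 7 pent-3-yn-2-one
Product: 8 (3Z)-4-iodopent-3-en-2-one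
Conditions: NaI, AcOH, rt
Reagents that add atoms: sodium iodide [Na+].[I-]
Why: Conjugate hydroiodination of the ynone (iodide adds at the β-carbon, the allenol is protonated anti) gives the (Z)-β-iodo enone and so fixes the C4–C5 olefin geometry with iodine cis to the acyl group.

Step 6
Reactants: 8 (3Z)-4-iodopent-3-en-2-one
Product: 9 (3Z)-4-iodo-2-(trimethylsilyloxy)penta-1,3-diene
Conditions: LiN(SiMe3)2, Me3SiCl, THF, −78 °C
Reagents that add atoms: chlorotrimethylsilane C[Si](C)(C)Cl
Why: Kinetic deprotonation of the acetyl methyl group with in situ silylation (silyl enol ether formation) by a non-nucleophilic base leaves the vinylogous acyl iodide intact.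

Step 7
Reactants: 9 (3Z)-4-iodo-2-(trimethylsilyloxy)penta-1,3-diene; 10 methyl pyruvate
Product: 11 methyl (2R,5Z)-6-iodo-2-methyl-4-oxo-2-(trimethylsilyloxy)hept-5-enoate
Conditions: Cu(OTf)2 (10 mol %), (R,R)-t-Bu-box [2,2′-isopropylidenebis((4R)-4-tert-butyl-2-oxazoline)] (11 mol %), THF, −78 °C; aprotic work-up
Reagents that add atoms: none
Why: Catalytic enantioselective Mukaiyama aldol addition to pyruvate chelated on the chiral divalent copper bis(oxazoline) complex, in which the enol silane attacks one face of the bound ketone (the (R,R)-ligand is the antipode of the one that gives (S)-tertiary aldols) and sets C11 as (R), the silyl group ending on the new tertiary oxygen.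

Step 8
Reactants: 6 (3Z)-6-iodo-1,1-dimethoxy-3-methylhex-3-ene; 11 methyl (2R,5Z)-6-iodo-2-methyl-4-oxo-2-(trimethylsilyloxy)hept-5-enoate
Product: 13 methyl (2R,5Z,9Z)-12,12-dimethoxy-2,6,10-trimethyl-4-oxo-2-(trimethylsilyloxy)dodeca-5,9-dienoate, via alkylzinc iodide 12 (not isolated)
Conditions: Zn dust, LiCl, THF, 35 °C; then 11, Pd(dppf)Cl2 (5 mol %), THF, rt
Reagents that add atoms: none
Why: Zinc insertion into the primary iodide and palladium-catalysed Negishi sp3–sp2 coupling with the β-iodo enone proceed with retention of olefin geometry and join C3 to C4, giving the complete (Z,Z) chain while ketone, ester, acetal and silyl ether are tolerated by the organozinc.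

Step 9
Reactants: 13 methyl (2R,5Z,9Z)-12,12-dimethoxy-2,6,10-trimethyl-4-oxo-2-(trimethylsilyloxy)dodeca-5,9-dienoate
Product: 15 methyl (2S,5Z,9Z)-3-bromo-12,12-dimethoxy-2,6,10-trimethyl-4-oxo-2-(trimethylsilyloxy)dodeca-5,9-dienoate, via silyl dienol ether 14 (not isolated)
Conditions: LiN(SiMe3)2, Me3SiCl, THF, −78 °C; then NBS, THF, −78 °C
Reagents that add atoms: N-bromosuccinimide O=C1CCC(=O)N1Br
Why: Kinetic α′-deprotonation of the enone with in situ silylation, then electrophilic bromination of the silyl dienol ether, brominates C7 regiospecifically; the C7 configuration is irrelevant because it becomes an enolate carbon in step 11 (C11 is unchanged, its descriptor reads S only because bromine changes the priorities).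

Step 10
Reactants: 15 methyl (2S,5Z,9Z)-3-bromo-12,12-dimethoxy-2,6,10-trimethyl-4-oxo-2-(trimethylsilyloxy)dodeca-5,9-dienoate
Product: 16 methyl (2S,5Z,9Z)-3-bromo-2,6,10-trimethyl-4,12-dioxo-2-(trimethylsilyloxy)dodeca-5,9-dienoate
Conditions: Et3SiOTf, 2,4,6-collidine, CH2Cl2, 0 °C; then H2O
Reagents that add atoms: water O
Why: Non-acidic acetal cleavage through the collidinium salt (silyl triflate–collidine method) frees the β,γ-unsaturated aldehyde without migration of the olefin into conjugation and without loss of the tertiary silyl ether or the α-bromo ketone.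

Step 11
Reactants: 16 methyl (2S,5Z,9Z)-3-bromo-2,6,10-trimethyl-4,12-dioxo-2-(trimethylsilyloxy)dodeca-5,9-dienoate
Product: 19 (1(10)Z,4Z,7R,8R,11R)-11-hydroxy-6-oxogermacra-1(10),4-dien-12,8-olide, via samarium enolate 17 (not isolated), via silylated lactone 18 (not isolated)
Conditions: SmI2 (2.5 equiv), THF, −78 °C, slow addition (2 mM), then 0 °C; DBU (0.2 equiv), CH2Cl2, rt; 1 M HCl, THF, 0 °C
Reagents that add atoms: none
Why: Samarium Reformatsky macrocyclisation, in which reduction of the α-bromo ketone gives a trivalent samarium enolate that adds to the aldehyde under high dilution to close the ten-membered ring at C7–C8, the aldolate lactonises onto the methyl ester, and DBU then equilibrates C7 (enolisation) and C8 (retro-oxa-Michael and re-addition) of the still silylated lactone (the silyl ether blocks retro-aldol cleavage of C7–C11) to the most stable γ-lactone with the C7 acyl branch trans to both C9 and the C11 methyl, which is the target's relative configuration relayed from C11.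

Step 12
Reactants: 19 (1(10)Z,4Z,7R,8R,11R)-11-hydroxy-6-oxogermacra-1(10),4-dien-12,8-olide
Product: 20 (1(10)Z,4Z,6R,7R,8R,11R)-6,11-dihydroxygermacra-1(10),4-dien-12,8-olide
Conditions: Et2BOMe, THF/MeOH (4:1), −78 °C; NaBH4; then AcOH, MeOH
Reagents that add atoms: none
Why: Narasaka–Prasad reduction, in which Et2BOMe ties the free C11 hydroxyl and the C6 ketone into a six-membered boron chelate cis-fused to the lactone and external hydride adds 1,2 to its exposed convex face, giving the 1,3-syn diol that corresponds to the C6 configuration of the target.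

Step 13
Reactants: 20 (1(10)Z,4Z,6R,7R,8R,11R)-6,11-dihydroxygermacra-1(10),4-dien-12,8-olide
Product: 21 (1(10)Z,4R,5S,6S,7R,8R,11R)-4,5-epoxy-6,11-dihydroxygermacr-1(10)-en-12,8-olide
Conditions: VO(acac)2 (5 mol %), t-BuOOH, CH2Cl2, 0 °C
Reagents that add atoms: tert-butyl hydroperoxide CC(C)(C)OO
Why: Hydroxyl-directed vanadium-catalysed epoxidation, in which the vanadate ester of the C6 hydroxyl delivers oxygen to the face of the allylic (Z)-C4=C5 olefin syn to that hydroxyl, as in eight- and nine-membered (Z)-cycloalk-2-enols, giving the cis-epoxy alcohol relationship of the target while the remote C1(10) olefin is untouched.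

Step 14
Reactants: 21 (1(10)Z,4R,5S,6S,7R,8R,11R)-4,5-epoxy-6,11-dihydroxygermacr-1(10)-en-12,8-olide
Product: 22 (1R,4R,5S,6S,7R,8R,10S,11R)-1,10:4,5-diepoxy-6,11-dihydroxygermacran-12,8-olide
Conditions: dimethyldioxirane, acetone, −20 °C
Reagents that add atoms: dimethyldioxirane CC1(C)OO1
Why: Neutral dioxirane epoxidation is stereospecific (cis-oxirane from the (Z)-olefin) and is expected to occur on the peripheral face of the folded ring, taken here to be the face syn to the C8–O bond as the target requires; this facial selectivity is substrate-controlled and not secured by precedent.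

Step 15
Reactants: 22 (1R,4R,5S,6S,7R,8R,10S,11R)-1,10:4,5-diepoxy-6,11-dihydroxygermacran-12,8-olide; 23 angelic acid
Product: 25 (1R,4R,5S,6S,7S,8R,10S,11R)-6,11-bis(angeloyloxy)-1,10:4,5-diepoxygermacran-12,8-olide, via mixed anhydride 24 (not isolated)
Conditions: 23 (6 equiv), 2,4,6-trichlorobenzoyl chloride (6 equiv), Et3N (7 equiv), toluene, rt, filter; then 22, toluene, 80 °C
Reagents that add atoms: angelic acid (second equivalent) C/C=C(/C)C(=O)O
Why: Yamaguchi-type acylation without a nucleophilic catalyst, in which two molecules of the preformed angelic 2,4,6-trichlorobenzoic mixed anhydride each transfer an angeloyl group (attack at the less hindered aliphatic carbonyl), one to the secondary C6 hydroxyl and one to the tertiary C11 hydroxyl, while avoiding the addition–elimination path that turns angelates into tiglates, and no stereocenter is touched (the C7 descriptor reads S only because acylation of the C6 oxygen changes the priorities).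

## Compound list

1 | 4-methylanisole | COc1ccc(C)cc1 | starting material
2 | 1-methoxy-4-methylcyclohexa-1,4-diene | COC1=CCC(C)=CC1 | intermediate
3 | methyl (3Z)-4-methyl-6-oxohex-3-enoate | COC(=O)C/C=C(/C)CC=O | intermediate
4 | methyl (3Z)-6,6-dimethoxy-4-methylhex-3-enoate | COC(=O)C/C=C(/C)CC(OC)OC | intermediate
5 | (3Z)-6,6-dimethoxy-4-methylhex-3-en-1-ol | OCC/C=C(/C)CC(OC)OC | intermediate
6 | (3Z)-6-iodo-1,1-dimethoxy-3-methylhex-3-ene | ICC/C=C(/C)CC(OC)OC | intermediate
7 | pent-3-yn-2-one | CC#CC(C)=O | starting material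
8 | (3Z)-4-iodopent-3-en-2-one | C/C(I)=C/C(C)=O | intermediate
9 | (3Z)-4-iodo-2-(trimethylsilyloxy)penta-1,3-diene | C/C(I)=C/C(=C)O[Si](C)(C)C | intermediate
10 | methyl pyruvate | COC(=O)C(C)=O | starting material
11 | methyl (2R,5Z)-6-iodo-2-methyl-4-oxo-2-(trimethylsilyloxy)hept-5-enoate | COC(=O)[C@](C)(O[Si](C)(C)C)CC(=O)/C=C(/C)I | intermediate
12 | [(3Z)-6,6-dimethoxy-4-methylhex-3-enyl]zinc iodide | I[Zn]CC/C=C(/C)CC(OC)OC | intermediate
13 | methyl (2R,5Z,9Z)-12,12-dimethoxy-2,6,10-trimethyl-4-oxo-2-(trimethylsilyloxy)dodeca-5,9-dienoate | COC(=O)[C@](C)(O[Si](C)(C)C)CC(=O)/C=C(/C)CC/C=C(/C)CC(OC)OC | intermediate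
14 | methyl (2R,5Z,9Z)-12,12-dimethoxy-2,6,10-trimethyl-2,4-bis(trimethylsilyloxy)dodeca-3,5,9-trienoate (C3=C4 geometry not defined) | COC(=O)[C@](C)(O[Si](C)(C)C)C=C(O[Si](C)(C)C)/C=C(/C)CC/C=C(/C)CC(OC)OC | intermediate
15 | methyl (2S,5Z,9Z)-3-bromo-12,12-dimethoxy-2,6,10-trimethyl-4-oxo-2-(trimethylsilyloxy)dodeca-5,9-dienoate (both C3 epimers) | COC(=O)[C@](C)(O[Si](C)(C)C)C(Br)C(=O)/C=C(/C)CC/C=C(/C)CC(OC)OC | intermediate
16 | methyl (2S,5Z,9Z)-3-bromo-2,6,10-trimethyl-4,12-dioxo-2-(trimethylsilyloxy)dodeca-5,9-dienoate (both C3 epimers) | COC(=O)[C@](C)(O[Si](C)(C)C)C(Br)C(=O)/C=C(/C)CC/C=C(/C)CC=O | intermediate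
17 | methyl (2R,5Z,9Z)-4-(diiodosamariooxy)-2,6,10-trimethyl-12-oxo-2-(trimethylsilyloxy)dodeca-3,5,9-trienoate (trivalent samarium enolate) | COC(=O)[C@](C)(O[Si](C)(C)C)C=C(O[Sm](I)I)/C=C(/C)CC/C=C(/C)CC=O | intermediate
18 | (1(10)Z,4Z,11R)-6-oxo-11-(trimethylsilyloxy)germacra-1(10),4-dien-12,8-olide (C7/C8 diastereomers) | C1/C(C)=C\C(=O)C2C(C/C(C)=C\C1)OC(=O)[C@]2(C)O[Si](C)(C)C | intermediate
19 | (1(10)Z,4Z,7R,8R,11R)-11-hydroxy-6-oxogermacra-1(10),4-dien-12,8-olide | C1/C(C)=C\C(=O)[C@@H]2[C@@H](C/C(C)=C\C1)OC(=O)[C@]2(C)O | intermediate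
20 | (1(10)Z,4Z,6R,7R,8R,11R)-6,11-dihydroxygermacra-1(10),4-dien-12,8-olide | C1/C(C)=C\[C@@H](O)[C@@H]2[C@@H](C/C(C)=C\C1)OC(=O)[C@]2(C)O | intermediate
21 | (1(10)Z,4R,5S,6S,7R,8R,11R)-4,5-epoxy-6,11-dihydroxygermacr-1(10)-en-12,8-olide | O[C@H]1[C@@H]2[C@@H](C/C(C)=C\CC[C@@]3(C)O[C@@H]13)OC(=O)[C@]2(C)O | intermediate
22 | (1R,4R,5S,6S,7R,8R,10S,11R)-1,10:4,5-diepoxy-6,11-dihydroxygermacran-12,8-olide | O[C@H]1[C@@H]2[C@@H](C[C@]3(C)O[C@@H]3CC[C@@]3(C)O[C@@H]13)OC(=O)[C@]2(C)O | intermediate
23 | angelic acid, (2Z)-2-methylbut-2-enoic acid | C/C=C(/C)C(=O)O | starting material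
24 | (2Z)-2-methylbut-2-enoic 2,4,6-trichlorobenzoic anhydride | C/C=C(/C)C(=O)OC(=O)c1c(Cl)cc(Cl)cc1Cl | intermediate
25 | (1R,4R,5S,6S,7S,8R,10S,11R)-6,11-bis(angeloyloxy)-1,10:4,5-diepoxygermacran-12,8-olide | C/C=C(/C)C(=O)O[C@H]1[C@@H]2[C@@H](C[C@]3(C)O[C@@H]3CC[C@@]3(C)O[C@@H]13)OC(=O)[C@]2(C)OC(=O)/C(C)=C\C | target

## Step count and weak points

Total: 15 steps (fragment A steps 1–4, fragment B steps 5–7, steps 8–15 after convergence). Longest linear sequence: 12 steps (1–4, 8–15) from 4-methylanisole.

The three steps most likely to fail: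

**Step 11 (ten-membered ring closure).** The samarium enolate may be quenched or oligomerise before it finds the aldehyde, or the closure may give a C7/C8 diastereomer that does not equilibrate cleanly. The fallback sets out from 13 and closes the ring on an oxocarbenium ion instead of an aldehyde. Silyl dienol ether 14 is made as in step 9 and treated with catalytic Me3SiOTf in CH2Cl2 at −78 °C and 1 mM (intramolecular Mukaiyama–Noyori acetal aldol) to give methyl (2R)-2-[(3Z,7Z)-10-methoxy-4,8-dimethyl-2-oxocyclodeca-3,7-dien-1-yl]-2-(trimethylsilyloxy)propanoate F1. DBU eliminates methanol to the cross-conjugated trienone methyl (2R)-2-[(4Z,8Z)-4,8-dimethyl-10-oxocyclodeca-1,4,8-trien-1-yl]-2-(trimethylsilyloxy)propanoate F2, which erases both C7 and C8. Me3SnOH followed by aqueous HCl gives (2R)-2-[(4Z,8Z)-4,8-dimethyl-10-oxocyclodeca-1,4,8-trien-1-yl]-2-hydroxypropanoic acid F3. Catalytic DBU then closes the lactone by reversible oxa-Michael addition under the same thermodynamic control, and the route is rejoined at 19.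

**Step 14 (face of the C1(10) epoxidation).** If the dioxirane delivers oxygen to the wrong face, the fallback sets out from 21 and inverts the outcome through a halohydrin. NBS in buffered aqueous THF forms the bromonium ion on that same accessible face and water opens it anti at the tertiary carbon to give (1S,4R,5S,6S,7R,8R,10S,11R)-1-bromo-4,5-epoxy-6,10,11-trihydroxygermacran-12,8-olide F4. Ag2O in THF closes the oxirane by SN2 displacement at C1, which places the oxygen on the opposite face to direct epoxidation, and the route is rejoined at 22.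

**Step 15 (tertiary angelate without isomerisation).** If the C11 hydroxyl resists the mixed anhydride or tiglate appears, the fallback sets out from 22 and builds the angelate double bond on the ester. Both hydroxyls are acylated under forcing DCC/DMAP conditions (acylation through the phosphoryl ketene) with two equivalents of 2-[bis(2,2,2-trifluoroethoxy)phosphoryl]propanoic acid, which cannot isomerise, to give (1R,4R,5S,6S,7S,8R,10S,11R)-1,10:4,5-diepoxygermacran-12,8-olide-6,11-diyl bis{2-[bis(2,2,2-trifluoroethoxy)phosphoryl]propanoate} F5. Still–Gennari olefination of both phosphonates with acetaldehyde (KN(SiMe3)2, 18-crown-6, THF, −78 °C) forms the two (Z)-2-methylbut-2-enoates, and the route is rejoined at 25.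

Further compounds

F1 | step 11 | methyl (2R)-2-[(3Z,7Z)-10-methoxy-4,8-dimethyl-2-oxocyclodeca-3,7-dien-1-yl]-2-(trimethylsilyloxy)propanoate (ring C1/C10 epimers) | C1/C(C)=C\C(=O)C(C(OC)C/C(C)=C\C1)[C@@](C)(O[Si](C)(C)C)C(=O)OC
F2 | step 11 | methyl (2R)-2-[(4Z,8Z)-4,8-dimethyl-10-oxocyclodeca-1,4,8-trien-1-yl]-2-(trimethylsilyloxy)propanoate | C1/C(C)=C\C(=O)C(=CC/C(C)=C\C1)[C@@](C)(O[Si](C)(C)C)C(=O)OC
F3 | step 11 | (2R)-2-[(4Z,8Z)-4,8-dimethyl-10-oxocyclodeca-1,4,8-trien-1-yl]-2-hydroxypropanoic acid | C1/C(C)=C\C(=O)C(=CC/C(C)=C\C1)[C@@](C)(O)C(=O)O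
F4 | step 14 | (1S,4R,5S,6S,7R,8R,10S,11R)-1-bromo-4,5-epoxy-6,10,11-trihydroxygermacran-12,8-olide | O[C@H]1[C@@H]2[C@@H](C[C@](C)(O)[C@@H](Br)CC[C@@]3(C)O[C@@H]13)OC(=O)[C@]2(C)O
F5 | step 15 | (1R,4R,5S,6S,7S,8R,10S,11R)-1,10:4,5-diepoxygermacran-12,8-olide-6,11-diyl bis{2-[bis(2,2,2-trifluoroethoxy)phosphoryl]propanoate} | CC(C(=O)O[C@H]1[C@@H]2[C@@H](C[C@]3(C)O[C@@H]3CC[C@@]3(C)O[C@@H]13)OC(=O)[C@]2(C)OC(=O)C(C)P(=O)(OCC(F)(F)F)OCC(F)(F)F)P(=O)(OCC(F)(F)F)OCC(F)(F)F
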